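## Retrosynthetic overview

1. Naming: ring A = styryl phenol; rings B and C = benzo rings of the inner and outer dihydrobenzofuran (benzofuran numbering O1, C2, C3, C3a–C7a in each); ring D = 3,5-dihydroxyphenyl on C3 of the outer unit; ring E = 2,4-dihydroxyphenyl on its C2; ring F = 4-hydroxyphenyl on C2 of the inner unit.
2. Target ⇒ four ArOH as ArOTf and four as ArOMe ⇒ HWE cut of the ring A–CH=CH–ring B olefin ⇒ inner dihydrofuran ring cut at O1–C7a and C3–C3a into a 3-methoxybenzyne (ring B) and a (2R,3R)-trans-oxirane ⇒ Shi epoxidation and HWE back to the outer aldehyde ⇒ outer dihydrofuran ring cut the same way into the same benzyne (ring C) and the (2R,3R)-oxirane of the ring E/ring D stilbene.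
3. Enabling feature: in ring C (and again in ring B) the ether oxygen O1 sits on C7a, the benzylic C3 on the neighbouring C3a, C3a is flanked on its other side by the C4 oxygen, and the last substituent is on C6. This O–C–C(–O) pattern is what a 3-alkoxybenzyne gives when an O-nucleophile adds to the aryne carbon remote from the alkoxy group and carbon is then captured at the carbon next to it. O1–C2–C3 with its two trans aryl groups is a masked trans-stilbene oxide.
4. The triflates on rings E, F and A are removable activating groups: they decide which oxirane C–O bond breaks, make the epoxides storable and mute the acid-labile sites; they are hydrolysed last.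
5. Ring order: all benzene rings are bought; the outer dihydrofuran ring is formed first (step 9), the inner one second (step 15), by one repeated cycle aryne insertion → aldehyde → stilbene → epoxide that draws twice on the single aryne source 12 and mirrors the olefin-to-benzofuran chain growth of the oligostilbenes with reversed polarity.

Key step: step 9

Assumption (remark on the chemistry): aryl triflates are used as electron-withdrawing phenol masks that are cleaved at sulfur at the end, and the D-fructose-derived Shi ketone is assumed to give the (R,R)-oxiranes from both trans-stilbenes, as it does from trans-stilbene itself.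

## Route

Step 1
Reactants: 1 2,4-dihydroxybenzaldehyde
Product: 2 4-formyl-1,3-phenylene bis(trifluoromethanesulfonate)
Conditions: Tf2O, pyridine, CH2Cl2, 0 °C
Reagents that add atoms: trifluoromethanesulfonic anhydride, O=S(=O)(OS(=O)(=O)C(F)(F)F)C(F)(F)F
Why: O-sulfonylation of both phenols with Tf2O/pyridine should give the bis-triflate, whose electron-poor ring E later steers the key step.

Step 2
Reactants: 2 4-formyl-1,3-phenylene bis(trifluoromethanesulfonate); 3 diethyl (3,5-dimethoxybenzyl)phosphonate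
Product: 4 4-[(E)-2-(3,5-dimethoxyphenyl)ethenyl]-1,3-phenylene bis(trifluoromethanesulfonate)
Conditions: NaH, THF, 0 °C to rt
Reagents that add atoms: none
Why: Horner–Wadsworth–Emmons olefination of the electron-poor aldehyde with the benzylic phosphonate anion should give the (E)-stilbene, the aryl triflates tolerating the non-nucleophilic base.

Step 3
Reactants: 4 4-[(E)-2-(3,5-dimethoxyphenyl)ethenyl]-1,3-phenylene bis(trifluoromethanesulfonate)
Product: 5 4-[(2R,3R)-3-(3,5-dimethoxyphenyl)oxiran-2-yl]-1,3-phenylene bis(trifluoromethanesulfonate)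
Conditions: D-fructose-derived Shi ketone (30 mol %), KHSO5 (as Oxone), K2CO3, Bu4NHSO4, MeCN/CH2(OMe)2/aq. Na2B4O7 buffer (pH 10.5), 0 °C
Reagents that add atoms: potassium peroxymonosulfate KHSO5, [K+].[O-]S(=O)(=O)OO
Why: Shi asymmetric epoxidation of a trans-stilbene through the chiral dioxirane should set both oxirane stereocentres as (2R,3R) under catalyst control, and the two triflates should keep the epoxide from ionising on handling.

Step 4
Reactants: 6 3-hydroxy-5-methoxybenzaldehyde
Product: 7 3-(1,3-dioxolan-2-yl)-5-methoxyphenol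
Conditions: HOCH2CH2OH, p-TsOH (cat.), toluene, reflux (Dean–Stark)
Reagents that add atoms: ethane-1,2-diol, OCCO
Why: acid-catalysed acetalisation with azeotropic removal of water masks the aldehyde against the organolithium, hydride and aryne chemistry that follows.

Step 5
Reactants: 7 3-(1,3-dioxolan-2-yl)-5-methoxyphenol
Product: 8 3-(1,3-dioxolan-2-yl)-5-methoxyphenyl diethylcarbamate
Conditions: Et2NCOCl, K2CO3, MeCN, reflux
Reagents that add atoms: diethylcarbamoyl chloride, CCN(CC)C(Cl)=O
Why: O-carbamoylation of the phenoxide installs a strong directing group for ortho-metalation.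

Step 6
Reactants: 8 3-(1,3-dioxolan-2-yl)-5-methoxyphenyl diethylcarbamate
Product: 10 5-(1,3-dioxolan-2-yl)-3-methoxy-2-(trimethylsilyl)phenyl diethylcarbamate, via aryllithium 9 (not isolated)
Conditions: s-BuLi, TMEDA, THF, −78 °C; then Me3SiCl, −78 °C to rt
Reagents that add atoms: chlorotrimethylsilane, C[Si](C)(C)Cl
Why: directed ortho-metalation should occur at the carbon between the carbamate and the methoxy group, which both activate it, and silylation at −78 °C should precede any anionic Fries shift.

Step 7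
Reactants: 10 5-(1,3-dioxolan-2-yl)-3-methoxy-2-(trimethylsilyl)phenyl diethylcarbamate
Product: 11 5-(1,3-dioxolan-2-yl)-3-methoxy-2-(trimethylsilyl)phenol
Conditions: LiAlH4, THF, 0 °C to reflux; H2O/aq. NaOH work-up
Reagents that add atoms: none
Why: hydride reduction cleaves the aryl carbamate to the phenol (the carbamoyl unit leaves as an N-methyl amine) without touching the aryl–silicon bond or the acetal.

Step 8
Reactants: 11 5-(1,3-dioxolan-2-yl)-3-methoxy-2-(trimethylsilyl)phenol
Product: 12 5-(1,3-dioxolan-2-yl)-3-methoxy-2-(trimethylsilyl)phenyl trifluoromethanesulfonate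
Conditions: Tf2O, pyridine, CH2Cl2, 0 °C
Reagents that add atoms: trifluoromethanesulfonic anhydride, O=S(=O)(OS(=O)(=O)C(F)(F)F)C(F)(F)F
Why: O-triflation of the ortho-silyl phenol gives the 2-(trimethylsilyl)aryl triflate, a fluoride-triggered aryne precursor that is made once and serves both insertion steps.

Step 9
Reactants: 5 4-[(2R,3R)-3-(3,5-dimethoxyphenyl)oxiran-2-yl]-1,3-phenylene bis(trifluoromethanesulfonate); 12 5-(1,3-dioxolan-2-yl)-3-methoxy-2-(trimethylsilyl)phenyl trifluoromethanesulfonate
Product: 15 4-[(2S,3S)-3-(3,5-dimethoxyphenyl)-6-(1,3-dioxolan-2-yl)-4-methoxy-2,3-dihydro-1-benzofuran-2-yl]-1,3-phenylene bis(trifluoromethanesulfonate), via aryne 13 (not isolated), via oxonium betaine 14 (not isolated)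
Conditions: CsF, MeCN, rt to 40 °C (12 added slowly, 2.5 equiv)
Reagents that add atoms: none
Why: Proposed new method: fluoride-induced 1,2-elimination of 12 gives the 3-methoxybenzyne 13, and the oxirane oxygen of 5 should add to the aryne carbon remote from OMe (the usual polarisation of 3-alkoxyarynes), which forms O1–C7a and leaves the aryl anion on C3a, next to OMe, in betaine 14. The strained O-aryl oxiranium should ionise at O–C3, because a benzylic cation beside the 3,5-dimethoxyphenyl ring D is far better than one beside the bis(triflyloxy)phenyl ring E, and the ion pair then collapses to the C3–C3a bond; the five-membered dihydrofuran ring is thus closed by anion–cation recombination inside a tethered ion pair (a Stevens-like shift of C3 from O to the ortho carbon), not by an SN2 displacement. The closest known reaction type is the insertion of arynes into the benzylic C–O bond of styrene oxide to give 3-aryl-2,3-dihydrobenzofurans; new here are the 2,3-diaryl oxirane and the transfer of configuration. No stereocentre is created: C2 keeps its C–O bond and so its configuration, and C3 should be retained because C3a is held by the O1–C7a tether on the face that the oxygen leaves and the trans arrangement of the two aryl groups is also the preferred mode of ring closure, so the (2R,3R)-oxirane should map onto the (2S,3S)-trans ring (the descriptors change only through CIP priorities). The step needs three selectivities: aryne regiochemistry (secured by the 3-OMe group), the site of C–O cleavage (secured by the two triflates on ring E) and retention at C3 (secured by the tether and by the fixed C2 centre).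

Step 10
Reactants: 15 4-[(2S,3S)-3-(3,5-dimethoxyphenyl)-6-(1,3-dioxolan-2-yl)-4-methoxy-2,3-dihydro-1-benzofuran-2-yl]-1,3-phenylene bis(trifluoromethanesulfonate)
Product: 16 4-[(2S,3S)-3-(3,5-dimethoxyphenyl)-6-formyl-4-methoxy-2,3-dihydro-1-benzofuran-2-yl]-1,3-phenylene bis(trifluoromethanesulfonate)
Conditions: 1 M aq. HCl, THF, rt
Reagents that add atoms: water, O
Why: aqueous acid hydrolysis of the dioxolane frees the aldehyde, while the triflate-deactivated ring E keeps the benzylic C2–O1 bond from ionising.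

Step 11
Reactants: 17 4-methylphenyl trifluoromethanesulfonate
Product: 18 4-(bromomethyl)phenyl trifluoromethanesulfonate
Conditions: NBS, AIBN (cat.), PhCF3, 80 °C
Reagents that add atoms: N-bromosuccinimide, O=C1CCC(=O)N1Br
Why: Wohl–Ziegler radical bromination is selective for the benzylic methyl group of the deactivated arene.

Step 12
Reactants: 18 4-(bromomethyl)phenyl trifluoromethanesulfonate
Product: 19 diethyl {4-[(trifluoromethanesulfonyl)oxy]benzyl}phosphonate
Conditions: P(OEt)3, neat, 130 °C
Reagents that add atoms: triethyl phosphite, CCOP(OCC)OCC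
Why: Michaelis–Arbuzov reaction of the benzylic bromide with triethyl phosphite gives the phosphonate, the aryl triflate being inert without a metal catalyst.

Step 13
Reactants: 16 4-[(2S,3S)-3-(3,5-dimethoxyphenyl)-6-formyl-4-methoxy-2,3-dihydro-1-benzofuran-2-yl]-1,3-phenylene bis(trifluoromethanesulfonate); 19 diethyl {4-[(trifluoromethanesulfonyl)oxy]benzyl}phosphonate
Product: 20 4-[(2S,3S)-3-(3,5-dimethoxyphenyl)-4-methoxy-6-{(E)-2-[4-(trifluoromethanesulfonyloxy)phenyl]ethenyl}-2,3-dihydro-1-benzofuran-2-yl]-1,3-phenylene bis(trifluoromethanesulfonate)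
Conditions: NaH, THF, 0 °C to rt
Reagents that add atoms: none
Why: Horner–Wadsworth–Emmons olefination should give the (E)-stilbene that carries ring F as its triflate, and the non-acidic C2 and C3 stereocentres are not at risk.

Step 14
Reactants: 20 4-[(2S,3S)-3-(3,5-dimethoxyphenyl)-4-methoxy-6-{(E)-2-[4-(trifluoromethanesulfonyloxy)phenyl]ethenyl}-2,3-dihydro-1-benzofuran-2-yl]-1,3-phenylene bis(trifluoromethanesulfonate)
Product: 21 4-[(2S,3S)-3-(3,5-dimethoxyphenyl)-4-methoxy-6-{(2R,3R)-3-[4-(trifluoromethanesulfonyloxy)phenyl]oxiran-2-yl}-2,3-dihydro-1-benzofuran-2-yl]-1,3-phenylene bis(trifluoromethanesulfonate)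
Conditions: D-fructose-derived Shi ketone (30 mol %), KHSO5 (as Oxone), K2CO3, Bu4NHSO4, MeCN/CH2(OMe)2/aq. Na2B4O7 buffer (pH 10.5), 0 °C
Reagents that add atoms: potassium peroxymonosulfate KHSO5, [K+].[O-]S(=O)(=O)OO
Why: Shi epoxidation of the trans-stilbene should set the two new oxirane stereocentres as (2R,3R) under catalyst control, the existing stereocentres being too remote to interfere.

Step 15
Reactants: 21 4-[(2S,3S)-3-(3,5-dimethoxyphenyl)-4-methoxy-6-{(2R,3R)-3-[4-(trifluoromethanesulfonyloxy)phenyl]oxiran-2-yl}-2,3-dihydro-1-benzofuran-2-yl]-1,3-phenylene bis(trifluoromethanesulfonate); 12 5-(1,3-dioxolan-2-yl)-3-methoxy-2-(trimethylsilyl)phenyl trifluoromethanesulfonate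
Product: 23 (2S,3S)-6-(1,3-dioxolan-2-yl)-4-methoxy-2-[4-(trifluoromethanesulfonyloxy)phenyl]-2,3-dihydro-1-benzofuran bearing at C3 the C6 of the (2S,3S)-2-[2,4-bis(trifluoromethanesulfonyloxy)phenyl]-3-(3,5-dimethoxyphenyl)-4-methoxy-2,3-dihydro-1-benzofuran unit, via oxonium betaine 22 (not isolated)
Conditions: CsF, MeCN, rt to 40 °C (12 added slowly, 2.5 equiv)
Reagents that add atoms: none
Why: Proposed new method: the aryne insertion of step 9 is repeated with a second portion of 12 (closest known type: aryne insertion into the benzylic C–O bond of styrene oxide), in which the oxirane oxygen of 21 adds to the carbon remote from OMe of the benzyne that fluoride releases from 12 exactly as in step 9 (the transient already numbered 13), betaine 22 ionises at the O–C bond beside ring C (para-alkyl-substituted, whereas ring F is deactivated by its triflate) and the tethered ion pair collapses with retention, so that the (2R,3R)-oxirane should become the (2S,3S)-trans ring on ring B.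

Step 16
Reactants: 23 the bis(dihydrobenzofuran) acetal of step 15
Product: 24 (2S,3S)-6-formyl-4-methoxy-2-[4-(trifluoromethanesulfonyloxy)phenyl]-2,3-dihydro-1-benzofuran bearing at C3 the C6 of the (2S,3S)-2-[2,4-bis(trifluoromethanesulfonyloxy)phenyl]-3-(3,5-dimethoxyphenyl)-4-methoxy-2,3-dihydro-1-benzofuran unit
Conditions: 1 M aq. HCl, THF, rt
Reagents that add atoms: water, O
Why: acetal hydrolysis frees the ring B aldehyde, both benzylic C2–O1 bonds being protected from ionisation by their triflate-bearing aryl groups.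

Step 17
Reactants: 24 the bis(dihydrobenzofuran) aldehyde of step 16; 19 diethyl {4-[(trifluoromethanesulfonyl)oxy]benzyl}phosphonate
Product: 25 tetra-O-triflyl tetra-O-methyl target: 24 in which the formyl group is replaced by (E)-2-[4-(trifluoromethanesulfonyloxy)phenyl]ethenyl
Conditions: NaH, THF, 0 °C to rt
Reagents that add atoms: none
Why: a second Horner–Wadsworth–Emmons olefination should install the (E)-styryl unit with ring A as its triflate, which keeps the stilbene electron-poor for the acid step that follows.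

Step 18
Reactants: 25 tetra-O-triflyl tetra-O-methyl target
Product: 26 tetra-O-triflyl target (free OH at C4 of rings B and C and at C3/C5 of ring D; OTf on rings A, E and F)
Conditions: BBr3, CH2Cl2, −78 to 0 °C; then MeOH/H2O
Reagents that add atoms: none
Why: BBr3 cleaves the four aryl methyl ethers by Lewis acid complexation and bromide attack at methyl, while the inert triflates keep rings A, E and F electron-poor so that neither benzylic C2–O bond ionises nor the stilbene is protonated.

Step 19
Reactants: 26 tetra-O-triflyl target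
Product: 27 target (CNP0118407.1)
Conditions: Et4NOH (aq.), 1,4-dioxane, rt, under Ar; then aq. NH4Cl
Reagents that add atoms: none
Why: hydroxide attacks sulfur of the four aryl triflates (S–O cleavage), which releases the phenols without breaking any C–O bond or touching the four stereocentres.

## Compound list

1 | 2,4-dihydroxybenzaldehyde | O=Cc1ccc(O)cc1O | starting material
2 | 4-formyl-1,3-phenylene bis(trifluoromethanesulfonate) | O=Cc1ccc(OS(=O)(=O)C(F)(F)F)cc1OS(=O)(=O)C(F)(F)F | intermediate
3 | diethyl (3,5-dimethoxybenzyl)phosphonate | CCOP(=O)(Cc1cc(OC)cc(OC)c1)OCC | starting material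
4 | 4-[(E)-2-(3,5-dimethoxyphenyl)ethenyl]-1,3-phenylene bis(trifluoromethanesulfonate) | COc1cc(/C=C/c2ccc(OS(=O)(=O)C(F)(F)F)cc2OS(=O)(=O)C(F)(F)F)cc(OC)c1 | intermediate
5 | 4-[(2R,3R)-3-(3,5-dimethoxyphenyl)oxiran-2-yl]-1,3-phenylene bis(trifluoromethanesulfonate) | O1[C@H](c2ccc(OS(=O)(=O)C(F)(F)F)cc2OS(=O)(=O)C(F)(F)F)[C@H]1c3cc(OC)cc(OC)c3 | intermediate
6 | 3-hydroxy-5-methoxybenzaldehyde | COc1cc(O)cc(C=O)c1 | starting material
7 | 3-(1,3-dioxolan-2-yl)-5-methoxyphenol | COc1cc(O)cc(C2OCCO2)c1 | intermediate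
8 | 3-(1,3-dioxolan-2-yl)-5-methoxyphenyl diethylcarbamate | CCN(CC)C(=O)Oc1cc(OC)cc(C2OCCO2)c1 | intermediate
9 | [2-(diethylcarbamoyloxy)-4-(1,3-dioxolan-2-yl)-6-methoxyphenyl]lithium | CCN(CC)C(=O)Oc1cc(C2OCCO2)cc(OC)c1[Li] | intermediate
10 | 5-(1,3-dioxolan-2-yl)-3-methoxy-2-(trimethylsilyl)phenyl diethylcarbamate | CCN(CC)C(=O)Oc1cc(C2OCCO2)cc(OC)c1[Si](C)(C)C | intermediate
11 | 5-(1,3-dioxolan-2-yl)-3-methoxy-2-(trimethylsilyl)phenol | COc1cc(C2OCCO2)cc(O)c1[Si](C)(C)C | intermediate
12 | 5-(1,3-dioxolan-2-yl)-3-methoxy-2-(trimethylsilyl)phenyl trifluoromethanesulfonate | COc1cc(C2OCCO2)cc(OS(=O)(=O)C(F)(F)F)c1[Si](C)(C)C | intermediate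
13 | 5-(1,3-dioxolan-2-yl)-3-methoxybenzyne (aryne released from 12 by fluoride) | COC1=CC(C2OCCO2)=CC#C1 | intermediate
14 | oxonium betaine from 13 and 5 (O-aryl oxiranium with the aryl anion on the carbon between O and OMe) | COc1cc(C2OCCO2)cc([O+]3[C@H](c4ccc(OS(=O)(=O)C(F)(F)F)cc4OS(=O)(=O)C(F)(F)F)[C@H]3c5cc(OC)cc(OC)c5)[c-]1 | intermediate
15 | 4-[(2S,3S)-3-(3,5-dimethoxyphenyl)-6-(1,3-dioxolan-2-yl)-4-methoxy-2,3-dihydro-1-benzofuran-2-yl]-1,3-phenylene bis(trifluoromethanesulfonate) | O1CCOC1c1cc(OC)c2c(c1)O[C@H](c1ccc(OS(=O)(=O)C(F)(F)F)cc1OS(=O)(=O)C(F)(F)F)[C@H]2c1cc(OC)cc(OC)c1 | intermediate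
16 | 4-[(2S,3S)-3-(3,5-dimethoxyphenyl)-6-formyl-4-methoxy-2,3-dihydro-1-benzofuran-2-yl]-1,3-phenylene bis(trifluoromethanesulfonate) | O=Cc1cc(OC)c2c(c1)O[C@H](c1ccc(OS(=O)(=O)C(F)(F)F)cc1OS(=O)(=O)C(F)(F)F)[C@H]2c1cc(OC)cc(OC)c1 | intermediate
17 | 4-methylphenyl trifluoromethanesulfonate | Cc1ccc(OS(=O)(=O)C(F)(F)F)cc1 | starting material
18 | 4-(bromomethyl)phenyl trifluoromethanesulfonate | BrCc1ccc(OS(=O)(=O)C(F)(F)F)cc1 | intermediate
19 | diethyl {4-[(trifluoromethanesulfonyl)oxy]benzyl}phosphonate | CCOP(=O)(Cc1ccc(OS(=O)(=O)C(F)(F)F)cc1)OCC | intermediate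
20 | 4-[(2S,3S)-3-(3,5-dimethoxyphenyl)-4-methoxy-6-{(E)-2-[4-(trifluoromethanesulfonyloxy)phenyl]ethenyl}-2,3-dihydro-1-benzofuran-2-yl]-1,3-phenylene bis(trifluoromethanesulfonate) | FC(F)(F)S(=O)(=O)Oc1ccc(/C=C/c2cc(OC)c3c(c2)O[C@H](c2ccc(OS(=O)(=O)C(F)(F)F)cc2OS(=O)(=O)C(F)(F)F)[C@H]3c2cc(OC)cc(OC)c2)cc1 | intermediate
21 | 4-[(2S,3S)-3-(3,5-dimethoxyphenyl)-4-methoxy-6-{(2R,3R)-3-[4-(trifluoromethanesulfonyloxy)phenyl]oxiran-2-yl}-2,3-dihydro-1-benzofuran-2-yl]-1,3-phenylene bis(trifluoromethanesulfonate) | O1[C@H](c2ccc(OS(=O)(=O)C(F)(F)F)cc2)[C@H]1c1cc(OC)c2c(c1)O[C@H](c1ccc(OS(=O)(=O)C(F)(F)F)cc1OS(=O)(=O)C(F)(F)F)[C@H]2c1cc(OC)cc(OC)c1 | intermediate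
22 | oxonium betaine from the benzyne of 12 and 21 | COc1cc(C2OCCO2)cc([O+]3[C@H](c4ccc(OS(=O)(=O)C(F)(F)F)cc4)[C@H]3c5cc(OC)c6c(c5)O[C@H](c7ccc(OS(=O)(=O)C(F)(F)F)cc7OS(=O)(=O)C(F)(F)F)[C@H]6c8cc(OC)cc(OC)c8)[c-]1 | intermediate
23 | bis(dihydrobenzofuran) acetal (2S,3S in both rings; inner ring 6-(1,3-dioxolan-2-yl)-4-methoxy-2-[4-(triflyloxy)phenyl]; its C3 bears C6 of the outer ring of 15) | O1CCOC1c1cc(OC)c2c(c1)O[C@H](c1ccc(OS(=O)(=O)C(F)(F)F)cc1)[C@H]2c1cc(OC)c2c(c1)O[C@H](c1ccc(OS(=O)(=O)C(F)(F)F)cc1OS(=O)(=O)C(F)(F)F)[C@H]2c1cc(OC)cc(OC)c1 | intermediate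
24 | bis(dihydrobenzofuran) aldehyde (23 with CHO in place of the dioxolane) | O=Cc1cc(OC)c2c(c1)O[C@H](c1ccc(OS(=O)(=O)C(F)(F)F)cc1)[C@H]2c1cc(OC)c2c(c1)O[C@H](c1ccc(OS(=O)(=O)C(F)(F)F)cc1OS(=O)(=O)C(F)(F)F)[C@H]2c1cc(OC)cc(OC)c1 | intermediate
25 | tetra-O-triflyl tetra-O-methyl target (OTf on rings A, E and F; OMe at C4 of rings B and C and at C3/C5 of ring D) | FC(F)(F)S(=O)(=O)Oc1ccc(/C=C/c2cc(OC)c3c(c2)O[C@H](c2ccc(OS(=O)(=O)C(F)(F)F)cc2)[C@H]3c2cc(OC)c3c(c2)O[C@H](c2ccc(OS(=O)(=O)C(F)(F)F)cc2OS(=O)(=O)C(F)(F)F)[C@H]3c2cc(OC)cc(OC)c2)cc1 | intermediate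
26 | tetra-O-triflyl target (OTf on rings A, E and F; four free OH) | FC(F)(F)S(=O)(=O)Oc1ccc(/C=C/c2cc(O)c3c(c2)O[C@H](c2ccc(OS(=O)(=O)C(F)(F)F)cc2)[C@H]3c2cc(O)c3c(c2)O[C@H](c2ccc(OS(=O)(=O)C(F)(F)F)cc2OS(=O)(=O)C(F)(F)F)[C@H]3c2cc(O)cc(O)c2)cc1 | intermediate
27 | CNP0118407.1 | Oc1ccc(/C=C/c2cc(O)c3c(c2)O[C@H](c2ccc(O)cc2)[C@H]3c2cc(O)c3c(c2)O[C@H](c2ccc(O)cc2O)[C@H]3c2cc(O)cc(O)c2)cc1 | target

## Summary and risks

Total step count: 19. Longest linear sequence: 14 steps (steps 4–10 and 13–19, from 6).

Steps most likely to fail: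

1. Step 9 (Proposed new method). The weakly nucleophilic oxirane oxygen may lose the race for the aryne to fluoride, solvent or the acetal oxygens. Rotation about C2–C3 in the ion pair before recombination would erode the configuration at C3, and a hydride shift in the cation would divert it to a ketone. The fallback uses known chemistry with the biosynthesis-like polarity; it sets out from 4 (and uses 7) and comes back to the route at 15. Stilbene 4 would be epoxidised with the enantiomeric Shi ketone (the L-fructose-derived ketone) to 4-[(2S,3S)-3-(3,5-dimethoxyphenyl)oxiran-2-yl]-1,3-phenylene bis(trifluoromethanesulfonate) F1. Friedel–Crafts opening of F1 by phenol 7 in (CF3)2CHOH, at the ring D benzylic carbon with inversion and at the arene carbon between OH and OMe (the site between the two oxygens, as resorcinols react in acid-mediated C-alkylations), should give (1R,2S)-1-[2,4-bis(trifluoromethanesulfonyloxy)phenyl]-2-(3,5-dimethoxyphenyl)-2-[4-(1,3-dioxolan-2-yl)-2-hydroxy-6-methoxyphenyl]ethan-1-ol F2. Mitsunobu cycloetherification (PPh3, DIAD, THF) with inversion at the carbinol carbon would then close O1–C2 and give 15; two inversions from the (2S,3S)-oxirane lead to the same (2S,3S)-trans ring as two retentions from 5.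

2. Step 15 (Proposed new method). The same process risks apply, and the ether oxygens of 21 can also compete for the aryne. The fallback sets out from 20 (and uses 7) and comes back at 23. Epoxidation of 20 with the enantiomeric Shi ketone should give the (2S,3S)-oxirane diastereomer of 21 F3. Friedel–Crafts opening by 7 in (CF3)2CHOH at the benzylic carbon beside ring C (inversion) should give the phenol-alcohol with (R)-carbinol and (S)-triarylmethine centres F4, and Mitsunobu ring closure with inversion should give 23.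

3. Step 19. Under strong hydroxide the fully unmasked polyphenolate forms. It is prone to air oxidation, and the phenoxides ortho and para to C2 on rings E and F can open the dihydrofuran rings reversibly through quinone methides, which may be followed by irreversible loss of the C3 proton. At the last step any such damage ends in a polar octaphenol that is hard to purify. The fallback changes the protecting-group logic: the hydroxide treatment is moved to the robust tetramethyl ether stage, where by-products can still be separated, and the last step becomes a nearly neutral ammonolysis. It sets out from 25 and comes back at 27. The triflates of 25 would be cleaved first (Et4NOH, dioxane) to the tetraphenol tetramethyl ether F5, which is acetylated (Ac2O, pyridine) to the tetraacetate F6. BBr3 demethylation with the acetates as the deactivating groups should give the tetraacetate of the target F7, and NH3 in MeOH at 0 °C would release 27.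

Further compounds
F1 | step 9 | 4-[(2S,3S)-3-(3,5-dimethoxyphenyl)oxiran-2-yl]-1,3-phenylene bis(trifluoromethanesulfonate) | O1[C@@H](c2ccc(OS(=O)(=O)C(F)(F)F)cc2OS(=O)(=O)C(F)(F)F)[C@@H]1c3cc(OC)cc(OC)c3
F2 | step 9 | (1R,2S)-1-[2,4-bis(trifluoromethanesulfonyloxy)phenyl]-2-(3,5-dimethoxyphenyl)-2-[4-(1,3-dioxolan-2-yl)-2-hydroxy-6-methoxyphenyl]ethan-1-ol | O[C@@H](c1ccc(OS(=O)(=O)C(F)(F)F)cc1OS(=O)(=O)C(F)(F)F)[C@H](c1c(O)cc(C2OCCO2)cc1OC)c1cc(OC)cc(OC)c1
F3 | step 15 | (2S,3S)-oxirane diastereomer of 21 | O1[C@@H](c2ccc(OS(=O)(=O)C(F)(F)F)cc2)[C@@H]1c1cc(OC)c2c(c1)O[C@H](c1ccc(OS(=O)(=O)C(F)(F)F)cc1OS(=O)(=O)C(F)(F)F)[C@H]2c1cc(OC)cc(OC)c1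
F4 | step 15 | phenol-alcohol from F3 and 7 ((R)-carbinol bearing ring F; (S)-methine bearing the phenol ring and ring C) | O[C@@H](c1ccc(OS(=O)(=O)C(F)(F)F)cc1)[C@H](c1c(O)cc(C2OCCO2)cc1OC)c1cc(OC)c2c(c1)O[C@H](c1ccc(OS(=O)(=O)C(F)(F)F)cc1OS(=O)(=O)C(F)(F)F)[C@H]2c1cc(OC)cc(OC)c1
F5 | step 19 | tetra-O-methyl target (free OH on rings A, E and F) | Oc1ccc(/C=C/c2cc(OC)c3c(c2)O[C@H](c2ccc(O)cc2)[C@H]3c2cc(OC)c3c(c2)O[C@H](c2ccc(O)cc2O)[C@H]3c2cc(OC)cc(OC)c2)cc1
F6 | step 19 | tetra-O-acetyl tetra-O-methyl target | CC(=O)Oc1ccc(/C=C/c2cc(OC)c3c(c2)O[C@H](c2ccc(OC(C)=O)cc2)[C@H]3c2cc(OC)c3c(c2)O[C@H](c2ccc(OC(C)=O)cc2OC(C)=O)[C@H]3c2cc(OC)cc(OC)c2)cc1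
F7 | step 19 | tetra-O-acetyl target (acetates on rings A, E and F) | CC(=O)Oc1ccc(/C=C/c2cc(O)c3c(c2)O[C@H](c2ccc(OC(C)=O)cc2)[C@H]3c2cc(O)c3c(c2)O[C@H](c2ccc(OC(C)=O)cc2OC(C)=O)[C@H]3c2cc(O)cc(O)c2)cc1
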